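**Retrosynthetic overview**
- Last C–C bond: Stille coupling of the ring A E-vinylstannane 17 (Sn on C8) with the α-bromo Z-ylidenebutenolide 32, then removal of both silyl ethers.
- 32 comes from a tandem Sonogashira–lactonization of the ring B polyenyne 28 with (E)-2,3-dibromoacrylic acid 30; 28 comes from an HWE union of dienynal 22 (ring B enol triflate + (E)-3-methylpent-2-en-4-yn-1-ol) with the silyl enynyl phosphonate 26.
- Ring A rests on its vicinal tertiary diol: O5 and O6 are trans, and O5 lies on the same face as C7, the carbon carried by C6. A tert-butyl carbonate on O7 can therefore hand its carbonyl oxygen to C5 of a 5,6-oxirane lying cis to O3, with inversion (11 → 12).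
- 11 comes from ketoisophorone via (4R,6R)-actinol, the enol triflate 5 (shared with ring B), carbonylation (C7), reduction and tartrate-controlled epoxidation.
- Ring order: both carbocycles are preformed; oxirane (step 6), temporary 1,3-dioxan-2-one (step 8), butenolide (step 22).

Key step: step 8

Remark: ring A is numbered as in carotenoids (C1 gem-dimethyl, C3 carbinol, C5 methyl carbinol, C6 quaternary carbinol, C7 the exocyclic carbon on C6, C8 the next chain carbon). It is assumed that L-(+)-diethyl tartrate overrides the intrinsic facial bias of alkene 7.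

**Route**

Step 1
Reactants: 1 ketoisophorone
Product: 3 (4R,6R)-actinol [(4R,6R)-4-hydroxy-2,2,6-trimethylcyclohexanone], via (6R)-levodione 2 (not isolated)
Conditions: old yellow enzyme 2, NADPH (cat.), D-glucose, glucose dehydrogenase, phosphate buffer pH 7, 30 °C; then levodione reductase, NADH (cat.), same pot
Reagents that add atoms: none
Why: Enzymatic ene reduction of the enone C=C should set C6 as R, and the reductase should then deliver hydride to the unhindered C4 carbonyl to set C4 as R (two-enzyme asymmetric bioreduction).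

Step 2
Reactants: 3 (4R,6R)-actinol
Product: 4 (4R,6R)-4-(tert-butyldimethylsilyloxy)-2,2,6-trimethylcyclohexanone
Conditions: TBSCl, imidazole, DMF, rt
Reagents that add atoms: tert-butyldimethylsilyl chloride, CC(C)(C)[Si](C)(C)Cl
Why: Imidazole-promoted silylation of the secondary alcohol, with no stereocenter touched.

Step 3
Reactants: 4 silyl ether of actinol
Product: 5 (4R)-4-(tert-butyldimethylsilyloxy)-2,6,6-trimethylcyclohex-1-en-1-yl trifluoromethanesulfonate
Conditions: KHMDS, THF, −78 °C; PhNTf2, −78 to 0 °C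
Reagents that add atoms: N-phenylbis(trifluoromethanesulfonimide), O=S(=O)(N(c1ccccc1)S(=O)(=O)C(F)(F)F)C(F)(F)F
Why: Only C6 carries an α-hydrogen, so the enolate forms at one site and is O-sulfonylated (enol triflate formation); the C6 stereocenter is given up on purpose and C4 is untouched.

Step 4
Reactants: 5 enol triflate
Product: 6 methyl (4R)-4-(tert-butyldimethylsilyloxy)-2,6,6-trimethylcyclohex-1-ene-1-carboxylate
Conditions: Pd(OAc)2 (cat.), PPh3, CO (1 atm), MeOH, Et3N, DMF, 60 °C
Reagents that add atoms: carbon monoxide, [C-]#[O+]; methanol, CO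
Why: Palladium-catalysed alkoxycarbonylation of the vinyl triflate (oxidative addition, CO insertion, methanolysis) introduces C7.

Step 5
Reactants: 6 methyl ester
Product: 7 [(4R)-4-(tert-butyldimethylsilyloxy)-2,6,6-trimethylcyclohex-1-en-1-yl]methanol
Conditions: DIBAL-H, CH2Cl2, −78 to 0 °C; Rochelle salt work-up
Reagents that add atoms: none
Why: Hydride reduction of the conjugated ester to the allylic alcohol, which leaves the tetrasubstituted alkene and the silyl ether alone.

Step 6
Reactants: 7 allylic alcohol; 8 tert-butyl hydroperoxide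
Product: 9 [(1S,4S,6S)-4-(tert-butyldimethylsilyloxy)-2,2,6-trimethyl-7-oxabicyclo[4.1.0]heptan-1-yl]methanol (oxirane cis to the silyloxy group; 3S,5S,6S in carotenoid numbering)
Conditions: Ti(OiPr)4 (0.3 equiv), L-(+)-diethyl tartrate (0.36 equiv), 4 Å molecular sieves, CH2Cl2, −20 °C
Reagents that add atoms: none
Why: Sharpless asymmetric epoxidation, in which the L-(+)-tartrate titanium complex should deliver oxygen to the face of C5=C6 that gives the 6S epoxy alcohol; this is the face cis to O3, so C5 and C6 are set by reagent control.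

Step 7
Reactants: 9 syn-epoxy alcohol; 10 di-tert-butyl dicarbonate
Product: 11 tert-butyl [(1S,4S,6S)-4-(tert-butyldimethylsilyloxy)-2,2,6-trimethyl-7-oxabicyclo[4.1.0]heptan-1-yl]methyl carbonate
Conditions: DMAP (cat.), CH2Cl2, rt
Reagents that add atoms: none
Why: DMAP-catalysed acylation of the primary alcohol under non-acidic conditions that should neither open nor rearrange the oxirane.

Step 8
Reactants: 11 epoxy tert-butyl carbonate
Product: 12 (4aS,7S,8aR)-7-(tert-butyldimethylsilyloxy)-4a-hydroxy-5,5,8a-trimethylhexahydro-4H-benzo[d][1,3]dioxin-2-one (cis-fused C5,C7 cyclic carbonate with free C6 hydroxyl)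
Conditions: BF3·OEt2 (0.5 equiv), CH2Cl2, −78 to −40 °C; Et3N quench
Reagents that add atoms: none
Why: Complexation of the epoxide oxygen by BF3 should weaken the C5–O bond in preference to the C6–O bond, since C5 (methyl and ring methylene substituents) tolerates cationic character better than C6, which is flanked by the quaternary C1 and carries the electron-poor CH2–O–CO2tBu group; the carbonate C=O oxygen, tethered through C7 on the ring face anti to the epoxide, then adds to C5 in an anti, trans-diaxial fashion and the resulting tert-butoxy dioxanylium ion sheds isobutene, the proton ending on O6. The nearest precedent is the Lewis-acid-induced cyclization of epoxy alcohol tert-butyl carbonates to cyclic carbonates with inversion at the attacked carbon. The 1,3-dioxan-2-one closes in the 6-endo mode (both epoxide carbons inside the new ring) and is cis-fused to ring A. C5 becomes R by inversion, dictated by the C6 configuration through the tether, whereas the C6–O bond stays intact, which makes the 5,6-diol trans and places O5 and C7 on the same face. The step needs attack at C5 and not at C6 (which would give a spiro five-membered carbonate) and trapping that is faster than 1,2-shift or proton loss from the incipient C5 cation; the electronic and steric deactivation of C6, the intramolecular nucleophile and the low temperature should provide both.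

Step 9
Reactants: 12 cyclic carbonate
Product: 13 (1R,2S,5S)-5-(tert-butyldimethylsilyloxy)-2-(hydroxymethyl)-1,3,3-trimethylcyclohexane-1,2-diol
Conditions: K2CO3 (cat.), MeOH, rt
Reagents that add atoms: none
Why: Base-catalysed transesterification with methanol releases the three hydroxyls as dimethyl carbonate forms, touching no stereocenter and leaving the secondary silyl ether.

Step 10
Reactants: 13 triol
Product: 14 (1R,2R,4S)-4-(tert-butyldimethylsilyloxy)-1,2-dihydroxy-2,6,6-trimethylcyclohexane-1-carbaldehyde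
Conditions: SO3·pyridine, DMSO, Et3N, CH2Cl2, 0 °C
Reagents that add atoms: none
Why: Parikh–Doering oxidation can act only on the primary alcohol because both other free hydroxyls are tertiary, and activated DMSO does not cleave 1,2-diols.

Step 11
Reactants: 14 α-hydroxy aldehyde; 15 dimethyl (1-diazo-2-oxopropyl)phosphonate (Ohira–Bestmann reagent)
Product: 16 (1R,2S,5S)-5-(tert-butyldimethylsilyloxy)-2-ethynyl-1,3,3-trimethylcyclohexane-1,2-diol
Conditions: K2CO3, MeOH, 0 °C to rt
Reagents that add atoms: none
Why: Seyferth–Gilbert homologation in the Ohira–Bestmann form turns the non-enolisable aldehyde into the terminal alkyne (C8 added) under mild carbonate conditions that spare the silyl ether and the tertiary hydroxyls.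

Step 12
Reactants: 16 ethynyl diol
Product: 17 (1R,2R,5S)-5-(tert-butyldimethylsilyloxy)-1,3,3-trimethyl-2-[(E)-2-(tributylstannyl)ethenyl]cyclohexane-1,2-diol
Conditions: Bu3SnH, Pd(PPh3)2Cl2 (cat.), THF, 0 °C
Reagents that add atoms: tributyltin hydride, CCCC[SnH](CCCC)CCCC
Why: Palladium-catalysed syn hydrostannation should place tin on the terminal carbon, because the fully substituted propargylic C6 blocks the internal position, giving the E vinylstannane.

Step 13
Reactants: 5 enol triflate; 18 (2E)-3-methylpent-2-en-4-yn-1-ol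
Product: 19 (2E)-5-[(4R)-4-(tert-butyldimethylsilyloxy)-2,6,6-trimethylcyclohex-1-en-1-yl]-3-methylpent-2-en-4-yn-1-ol
Conditions: Pd(PPh3)4 (cat.), CuI (cat.), Et3N, DMF, rt
Reagents that add atoms: none
Why: Sonogashira coupling of the vinyl triflate with the terminal alkyne, with the E geometry of the enynol carried through unchanged.

Step 14
Reactants: 19 ring B enynol
Product: 20 (2E)-5-[(4R)-4-(tert-butyldimethylsilyloxy)-2,6,6-trimethylcyclohex-1-en-1-yl]-3-methylpent-2-en-4-ynal
Conditions: MnO2, CH2Cl2, rt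
Reagents that add atoms: none
Why: MnO2 oxidises the allylic alcohol selectively to the enal without affecting the silyl ether or the enyne.

Step 15
Reactants: 20 ring B enynal; 21 (triphenylphosphoranylidene)acetaldehyde
Product: 22 (2E,4E)-7-[(4R)-4-(tert-butyldimethylsilyloxy)-2,6,6-trimethylcyclohex-1-en-1-yl]-5-methylhepta-2,4-dien-6-ynal
Conditions: toluene, 80 °C
Reagents that add atoms: none
Why: Wittig reaction with the stabilised formylmethylene ylide adds two carbons and should give the E enal, the more conjugated product aldehyde reacting more slowly than 20.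

Step 16
Reactants: 18 (2E)-3-methylpent-2-en-4-yn-1-ol
Product: 24 (2E)-3-methyl-5-(trimethylsilyl)pent-2-en-4-yn-1-ol, via bis-silylated enynol 23 (not isolated)
Conditions: n-BuLi (2.2 equiv), THF, −78 °C; Me3SiCl (2.3 equiv), −78 °C to rt; then 1 M HCl (aq), rt
Reagents that add atoms: chlorotrimethylsilane, C[Si](C)(C)Cl
Why: Double deprotonation and silylation, followed by acid hydrolysis of the labile O–Si bond only, masks the acidic alkyne C–H for the later olefination.

Step 17
Reactants: 24 C-silyl enynol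
Product: 25 [(3E)-5-bromo-3-methylpent-3-en-1-yn-1-yl]trimethylsilane
Conditions: CBr4, PPh3, CH2Cl2, 0 °C
Reagents that add atoms: tetrabromomethane, BrC(Br)(Br)Br
Why: Appel bromination of the primary allylic alcohol under neutral conditions, which should avoid allylic transposition and keep the E geometry.

Step 18
Reactants: 25 allylic bromide
Product: 26 diethyl [(2E)-3-methyl-5-(trimethylsilyl)pent-2-en-4-yn-1-yl]phosphonate
Conditions: P(OEt)3, neat, 110 °C
Reagents that add atoms: triethyl phosphite, CCOP(OCC)OCC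
Why: Michaelis–Arbuzov reaction of a primary allylic bromide.

Step 19
Reactants: 22 ring B dienynal; 26 enynyl phosphonate
Product: 27 trimethyl{(3E,5E,7E,9E)-12-[(4R)-4-(tert-butyldimethylsilyloxy)-2,6,6-trimethylcyclohex-1-en-1-yl]-3,10-dimethyldodeca-3,5,7,9-tetraene-1,11-diyn-1-yl}silane
Conditions: NaHMDS, THF, −78 °C; then 22, −78 to 0 °C, dark
Reagents that add atoms: none
Why: Horner–Wadsworth–Emmons olefination of the allylic phosphonate anion with the dienal should form the new disubstituted double bond E while the trisubstituted double bonds keep their geometry.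

Step 20
Reactants: 27 silyl polyenyne
Product: 28 ring B polyenyne, tert-butyl{[(1R)-4-[(3E,5E,7E,9E)-3,10-dimethyldodeca-3,5,7,9-tetraene-1,11-diyn-1-yl]-3,5,5-trimethylcyclohex-3-en-1-yl]oxy}dimethylsilane
Conditions: K2CO3 (cat.), MeOH–THF, rt, dark
Reagents that add atoms: none
Why: Carbonate-catalysed methanolysis cleaves the alkynyl C–Si bond but not the secondary TBS ether.

Step 21
Reactants: 29 propiolic acid
Product: 30 (2E)-2,3-dibromoprop-2-enoic acid
Conditions: Br2 (1.0 equiv), CHCl3, 0 °C to rt, dark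
Reagents that add atoms: bromine, BrBr
Why: Ionic anti addition of bromine to the alkyne gives the E dibromide, in which the C3 bromine is cis to the carboxyl group as the later lactonization requires.

Step 22
Reactants: 28 ring B polyenyne; 30 (2E)-2,3-dibromoprop-2-enoic acid
Product: 32 (5Z)-3-bromo-5-ylidenefuran-2(5H)-one carrying the ring B polyenyne chain, via bromo enynoic acid 31 (not isolated)
Conditions: Pd(PPh3)2Cl2 (cat.), CuI (cat.), Et3N, MeCN, rt, argon, dark
Reagents that add atoms: none
Why: Zerovalent palladium should insert into the more electrophilic C3–Br bond, Sonogashira coupling with 28 then gives 31 with retention, and the carboxylate cis to the alkyne adds 5-exo-dig in an anti sense to give the Z-ylidenebutenolide (tandem Sonogashira–lactonization).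

Step 23
Reactants: 32 bromobutenolide; 17 ring A vinylstannane
Product: 33 bis(tert-butyldimethylsilyl) ether of the target at O3 of ring A and O3 of ring B
Conditions: Pd2(dba)3 (cat.), AsPh3, NMP, rt to 40 °C, dark
Reagents that add atoms: none
Why: Stille coupling joins the butenolide α-carbon to C8 with retention of the E geometry of the stannane and tolerates the free tertiary hydroxyls and the lactone.

Step 24
Reactants: 33 bis-silyl ether
Product: 34 target CNP0163979.1 (3S,5R,6R in ring A; 3R in ring B)
Conditions: HF·pyridine, pyridine, THF, 0 °C to rt, dark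
Reagents that add atoms: none
Why: Buffered fluoride cleaves both secondary silyl ethers, and these mild conditions should leave the tertiary alcohols, the polyene and the butenolide untouched.

**Compound list**

1 | ketoisophorone (2,6,6-trimethylcyclohex-2-ene-1,4-dione) | CC1=CC(=O)CC(C)(C)C1=O | starting material
2 | (6R)-levodione [(6R)-2,2,6-trimethylcyclohexane-1,4-dione] | O=C1C(C)(C)CC(=O)C[C@H]1C | intermediate
3 | (4R,6R)-actinol [(4R,6R)-4-hydroxy-2,2,6-trimethylcyclohexanone] | O=C1C(C)(C)C[C@H](O)C[C@H]1C | intermediate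
4 | (4R,6R)-4-(tert-butyldimethylsilyloxy)-2,2,6-trimethylcyclohexanone | O=C1C(C)(C)C[C@H](O[Si](C)(C)C(C)(C)C)C[C@H]1C | intermediate
5 | (4R)-4-(tert-butyldimethylsilyloxy)-2,6,6-trimethylcyclohex-1-en-1-yl trifluoromethanesulfonate | CC1=C(OS(=O)(=O)C(F)(F)F)C(C)(C)C[C@H](O[Si](C)(C)C(C)(C)C)C1 | intermediate
6 | methyl (4R)-4-(tert-butyldimethylsilyloxy)-2,6,6-trimethylcyclohex-1-ene-1-carboxylate | CC1=C(C(=O)OC)C(C)(C)C[C@H](O[Si](C)(C)C(C)(C)C)C1 | intermediate
7 | [(4R)-4-(tert-butyldimethylsilyloxy)-2,6,6-trimethylcyclohex-1-en-1-yl]methanol | CC1=C(CO)C(C)(C)C[C@H](O[Si](C)(C)C(C)(C)C)C1 | intermediate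
8 | tert-butyl hydroperoxide | CC(C)(C)OO | starting material
9 | [(1S,4S,6S)-4-(tert-butyldimethylsilyloxy)-2,2,6-trimethyl-7-oxabicyclo[4.1.0]heptan-1-yl]methanol (syn-epoxy alcohol) | OC[C@@]1(O2)C(C)(C)C[C@H](O[Si](C)(C)C(C)(C)C)C[C@@]12C | intermediate
10 | di-tert-butyl dicarbonate | CC(C)(C)OC(=O)OC(=O)OC(C)(C)C | starting material
11 | tert-butyl [(1S,4S,6S)-4-(tert-butyldimethylsilyloxy)-2,2,6-trimethyl-7-oxabicyclo[4.1.0]heptan-1-yl]methyl carbonate | CC(C)(C)OC(=O)OC[C@@]1(O2)C(C)(C)C[C@H](O[Si](C)(C)C(C)(C)C)C[C@@]12C | intermediate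
12 | (4aS,7S,8aR)-7-(tert-butyldimethylsilyloxy)-4a-hydroxy-5,5,8a-trimethylhexahydro-4H-benzo[d][1,3]dioxin-2-one | O=C1OC[C@@]2(O)C(C)(C)C[C@H](O[Si](C)(C)C(C)(C)C)C[C@@]2(C)O1 | intermediate
13 | (1R,2S,5S)-5-(tert-butyldimethylsilyloxy)-2-(hydroxymethyl)-1,3,3-trimethylcyclohexane-1,2-diol | OC[C@@]1(O)C(C)(C)C[C@H](O[Si](C)(C)C(C)(C)C)C[C@@]1(C)O | intermediate
14 | (1R,2R,4S)-4-(tert-butyldimethylsilyloxy)-1,2-dihydroxy-2,6,6-trimethylcyclohexane-1-carbaldehyde | O=C[C@@]1(O)C(C)(C)C[C@H](O[Si](C)(C)C(C)(C)C)C[C@@]1(C)O | intermediate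
15 | dimethyl (1-diazo-2-oxopropyl)phosphonate | COP(=O)(OC)C(=[N+]=[N-])C(C)=O | starting material
16 | (1R,2S,5S)-5-(tert-butyldimethylsilyloxy)-2-ethynyl-1,3,3-trimethylcyclohexane-1,2-diol | C#C[C@@]1(O)C(C)(C)C[C@H](O[Si](C)(C)C(C)(C)C)C[C@@]1(C)O | intermediate
17 | (1R,2R,5S)-5-(tert-butyldimethylsilyloxy)-1,3,3-trimethyl-2-[(E)-2-(tributylstannyl)ethenyl]cyclohexane-1,2-diol | CCCC[Sn](CCCC)(CCCC)/C=C/[C@@]1(O)C(C)(C)C[C@H](O[Si](C)(C)C(C)(C)C)C[C@@]1(C)O | intermediate
18 | (2E)-3-methylpent-2-en-4-yn-1-ol | C#C/C(C)=C/CO | starting material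
19 | (2E)-5-[(4R)-4-(tert-butyldimethylsilyloxy)-2,6,6-trimethylcyclohex-1-en-1-yl]-3-methylpent-2-en-4-yn-1-ol | CC1=C(C#C/C(C)=C/CO)C(C)(C)C[C@H](O[Si](C)(C)C(C)(C)C)C1 | intermediate
20 | (2E)-5-[(4R)-4-(tert-butyldimethylsilyloxy)-2,6,6-trimethylcyclohex-1-en-1-yl]-3-methylpent-2-en-4-ynal | CC1=C(C#C/C(C)=C/C=O)C(C)(C)C[C@H](O[Si](C)(C)C(C)(C)C)C1 | intermediate
21 | (triphenylphosphoranylidene)acetaldehyde | O=CC=P(c1ccccc1)(c1ccccc1)c1ccccc1 | starting material
22 | (2E,4E)-7-[(4R)-4-(tert-butyldimethylsilyloxy)-2,6,6-trimethylcyclohex-1-en-1-yl]-5-methylhepta-2,4-dien-6-ynal | CC1=C(C#C/C(C)=C/C=C/C=O)C(C)(C)C[C@H](O[Si](C)(C)C(C)(C)C)C1 | intermediate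
23 | trimethyl{[(2E)-3-methyl-5-(trimethylsilyl)pent-2-en-4-yn-1-yl]oxy}silane | C[Si](C)(C)C#C/C(C)=C/CO[Si](C)(C)C | intermediate
24 | (2E)-3-methyl-5-(trimethylsilyl)pent-2-en-4-yn-1-ol | C[Si](C)(C)C#C/C(C)=C/CO | intermediate
25 | [(3E)-5-bromo-3-methylpent-3-en-1-yn-1-yl]trimethylsilane | C[Si](C)(C)C#C/C(C)=C/CBr | intermediate
26 | diethyl [(2E)-3-methyl-5-(trimethylsilyl)pent-2-en-4-yn-1-yl]phosphonate | CCOP(=O)(OCC)C/C=C(C)/C#C[Si](C)(C)C | intermediate
27 | trimethyl{(3E,5E,7E,9E)-12-[(4R)-4-(tert-butyldimethylsilyloxy)-2,6,6-trimethylcyclohex-1-en-1-yl]-3,10-dimethyldodeca-3,5,7,9-tetraene-1,11-diyn-1-yl}silane | CC1=C(C#C/C(C)=C/C=C/C=C/C=C(C)/C#C[Si](C)(C)C)C(C)(C)C[C@H](O[Si](C)(C)C(C)(C)C)C1 | intermediate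
28 | tert-butyl{[(1R)-4-[(3E,5E,7E,9E)-3,10-dimethyldodeca-3,5,7,9-tetraene-1,11-diyn-1-yl]-3,5,5-trimethylcyclohex-3-en-1-yl]oxy}dimethylsilane (ring B polyenyne) | CC1=C(C#C/C(C)=C/C=C/C=C/C=C(C)/C#C)C(C)(C)C[C@H](O[Si](C)(C)C(C)(C)C)C1 | intermediate
29 | propiolic acid | C#CC(=O)O | starting material
30 | (2E)-2,3-dibromoprop-2-enoic acid | OC(=O)/C(Br)=C\Br | intermediate
31 | (2E)-2-bromo-pent-2-en-4-ynoic acid carrying the ring B polyenyne chain at C5 (C3-alkynylated acid) | CC1=C(C#C/C(C)=C/C=C/C=C/C=C(C)/C#C/C=C(/Br)C(=O)O)C(C)(C)C[C@H](O[Si](C)(C)C(C)(C)C)C1 | intermediate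
32 | (5Z)-3-bromo-5-{(2E,4E,6E,8E)-11-[(4R)-4-(tert-butyldimethylsilyloxy)-2,6,6-trimethylcyclohex-1-en-1-yl]-2,9-dimethylundeca-2,4,6,8-tetraen-10-yn-1-ylidene}furan-2(5H)-one | CC1=C(C#C/C(C)=C/C=C/C=C/C=C(C)/C=C2C=C(Br)C(=O)O/2)C(C)(C)C[C@H](O[Si](C)(C)C(C)(C)C)C1 | intermediate
33 | bis(tert-butyldimethylsilyl) ether of the target (O3 of ring A and O3 of ring B) | CC1=C(C#C/C(C)=C/C=C/C=C/C=C(C)/C=C2C=C(/C=C/[C@@]3(O)C(C)(C)C[C@H](O[Si](C)(C)C(C)(C)C)C[C@@]3(C)O)C(=O)O/2)C(C)(C)C[C@H](O[Si](C)(C)C(C)(C)C)C1 | intermediate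
34 | CNP0163979.1 | CC1=C(C#C/C(C)=C/C=C/C=C/C=C(C)/C=C2C=C(/C=C/[C@@]3(O)C(C)(C)C[C@H](O)C[C@@]3(C)O)C(=O)O/2)C(C)(C)C[C@H](O)C1 | target

**Step count**

Total: 24 steps. Longest linear sequence: 14 steps (steps 1–12, 23 and 24, from ketoisophorone).

**Steps most likely to fail**

1. Step 8 (carbonate-tethered epoxide opening). The opening may occur at C6 to give the spiro five-membered carbonate. Trapping of the developing C5 cation may also be outrun by a ring-contracting 1,2-shift or by proton loss to an allylic alcohol, and the silyl ether may be lost to the Lewis acid. Fallback without a tether, by known chemistry: set out from epoxy alcohol 9 and hydrolyse the oxirane with catalytic HClO4 in THF–water at 0 °C. Acid-catalysed hydrolysis of a fully substituted epoxide proceeds by attack of water at the carbon that better carries positive charge (C5) with inversion, which gives the trans-diol directly as triol 13. The route is rejoined at 13 and steps 7–9 fall away; no compound outside the list is made (F0).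

2. Step 6 (tartrate-controlled epoxidation). Facial selectivity may be poor if reagent control has to work against the intrinsic preference of the ring for attack anti to the C3 substituent, and oxygen transfer to the hindered tetrasubstituted alkene may be sluggish. Fallback by substrate-directed epoxidation: set out from 7 and acylate with Boc2O/DMAP to the allylic tert-butyl carbonate F1. HF·pyridine then frees the C3 hydroxyl to give the homoallylic alcohol F2. VO(acac)2 with tert-butyl hydroperoxide in toluene delivers oxygen to C5=C6 from the face of the coordinating C3 hydroxyl (hydroxyl-directed epoxidation of a cyclic homoallylic alcohol), giving the syn-epoxy carbonate F3. TBSCl/imidazole returns to 11, so steps 6 and 7 are replaced.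

3. Step 22 (tandem Sonogashira–lactonization). The two C–Br bonds may not be discriminated cleanly, the product bromobutenolide may be alkynylated a second time, 6-endo closure to a pyranone may compete, and the polyenyne may degrade under the amine and copper conditions. Fallback that separates the events and closes the lactone last: set out from 28, 30 and 17. Fischer esterification of 30 (EtOH, cat. H2SO4) gives ethyl (2E)-2,3-dibromoprop-2-enoate F4. Sonogashira coupling of 28 with F4 at C3 (Pd(PPh3)4, CuI, Et3N) gives the bromo enynoate F5. Stille coupling of F5 with 17 (Pd2(dba)3, AsPh3) gives the 2-alkenyl enynoate F6. LiOH in THF–MeOH–water gives the enynoic acid F7, and AgNO3 (cat.) in acetone closes it 5-exo-dig to the Z-ylidenebutenolide 33. The route is rejoined at 33, so steps 22 and 23 are replaced.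

Further compounds
F0 | step 8 | none | none
F1 | step 6 | tert-butyl [(4R)-4-(tert-butyldimethylsilyloxy)-2,6,6-trimethylcyclohex-1-en-1-yl]methyl carbonate | CC1=C(COC(=O)OC(C)(C)C)C(C)(C)C[C@H](O[Si](C)(C)C(C)(C)C)C1
F2 | step 6 | tert-butyl [(4R)-4-hydroxy-2,6,6-trimethylcyclohex-1-en-1-yl]methyl carbonate | CC1=C(COC(=O)OC(C)(C)C)C(C)(C)C[C@H](O)C1
F3 | step 6 | tert-butyl [(1S,4S,6S)-4-hydroxy-2,2,6-trimethyl-7-oxabicyclo[4.1.0]heptan-1-yl]methyl carbonate | CC(C)(C)OC(=O)OC[C@@]1(O2)C(C)(C)C[C@H](O)C[C@@]12C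
F4 | step 22 | ethyl (2E)-2,3-dibromoprop-2-enoate | CCOC(=O)/C(Br)=C\Br
F5 | step 22 | ethyl (2E)-2-bromo-pent-2-en-4-ynoate carrying the ring B polyenyne chain at C5 | CC1=C(C#C/C(C)=C/C=C/C=C/C=C(C)/C#C/C=C(/Br)C(=O)OCC)C(C)(C)C[C@H](O[Si](C)(C)C(C)(C)C)C1
F6 | step 22 | ethyl 2-[(E)-2-(ring A)ethenyl]pent-2-en-4-ynoate carrying the ring B polyenyne chain at C5 (alkyne cis to the ester) | CC1=C(C#C/C(C)=C/C=C/C=C/C=C(C)/C#C/C=C(/C=C/[C@@]2(O)C(C)(C)C[C@H](O[Si](C)(C)C(C)(C)C)C[C@@]2(C)O)C(=O)OCC)C(C)(C)C[C@H](O[Si](C)(C)C(C)(C)C)C1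
F7 | step 22 | carboxylic acid of F6 | CC1=C(C#C/C(C)=C/C=C/C=C/C=C(C)/C#C/C=C(/C=C/[C@@]2(O)C(C)(C)C[C@H](O[Si](C)(C)C(C)(C)C)C[C@@]2(C)O)C(=O)O)C(C)(C)C[C@H](O[Si](C)(C)C(C)(C)C)C1
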